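Readings and results stem from a simulated flask from invented constants; noise was put on by code.

The reading at 72.0 h in the east flask showed target at 25.4%. That was the quick number you asked for, along with your hunch that ash should pay best because more substrate goes in.

| setting | east | north-east | flask |
|---|---|---|---|
| substrate | 0.062 M | 0.062 M | 0.062 M |
| temperature | 90 °C | 75 °C | 90 °C |
| remark | the very flask that is asked about, followed so far | run made earlier |  |
| time |  |  | 3.0 d |

- east (time / h: target / %, substrate / %): 6.00: 40.4, 37.5; 10.0: 39.2, 36.7; 15.0: 36.8, 34.7; 25.0: 34.3, 31.3; 40.0: 30.2, 27.6; 72.0: 25.4, 22.8
- north-east (time / h: target / %, substrate / %): 12.0: 39.5, 36.3; 20.0: 38.4, 29.6; 30.0: 35.7, 26.2; 48.0: 32.7, 24.1; 96.0: 27.8, 21.0; 144: 24.8, 17.3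

(scatter of a reading: 0.5 percentage points)

- ash: at 3.0 d add substrate, 50.0% of the amount charged, then wait 3.0 d
- alder: at 3.0 d raise the temperature by 15 K, then wait 3.0 d
- cedar: change nothing and wait 3.0 d more
- larch: at 3.0 d take out 90% of the target then present, then wait 3.0 d

- target, in percent of the substrate first charged, at 3.0 d
- which option adds most target ("none" when 2 percentage points or less is all one gets) (ash / alder / cedar / larch / none)
- target present, with what was taken out counted in, in percent of the substrate first charged, after ash
- target present, with what was taken out counted in, in percent of the substrate first charged, after alder

- what is taken out of target is counted as made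
- the numbers in the tables scatter by 0.5 percentage points (one standard deviation)
- what may be going on: substrate <-> target; target <-> isomer of the product A; isomer of the product A <-> isomer of the product B; target <-> isomer of the product C
- additions bring no volume worth counting

I answered with one quantity. Each step on the card turns one species into one other, so I took the steps as first-order. What is added or removed at 3.0 d then runs its own course on top of the unchanged flask, and I reckoned that correction and nothing else.

The east run is itself such a course, since it turned its charge into 25.4% target after 3.0 d. I called this share of a charge standing as target one wait later at 90 °C the keep.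

Target removed counts the same way, I argued, because in the east flask the ratio of target to substrate read 1.08 at 6.00 h and 1.11 at 72.0 h. This pre-equilibrium was reached far sooner than the wait lasts.

So ash adds 13 percentage points to the unchanged flask. Larch takes out 23 points and forgoes the keep of that, which leaves it 17 points ahead, more than ash.

Held over the further wait, the pace of the last two east readings comes to a loss of 11 points, less than the larch correction. That pace was slower than the one before it, so I took this loss as a high estimate. I therefore told you larch, not ash. The keep belongs to 90 °C, so my own reckoning gave no figure for alder; the figure below is the forecast's.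

The forecast said 25.2% (24.5% to 25.9%), larch as best, 33.2% after ash and 18.5% after alder, on the ground that “All steps are first-order, so superposition applies”.

The flask stood at 25.4%, larch came out best by adding 12 points, and alder ended at 28.4% against the forecast's 18.5%.

    substrate ⇌ target (K = 1.10, k = 0.710 /h, Ea = 103 kJ/mol, ΔH = −17.0 kJ/mol)
    target ⇌ isomer of the product A (K = 0.330, k = 0.280 /h, Ea = 124 kJ/mol, ΔH = −70.0 kJ/mol)
    isomer of the product A ⇌ isomer of the product B (K = 9.40, k = 0.0740 /h, Ea = 127 kJ/mol, ΔH = −6.00 kJ/mol)
    target ⇌ isomer of the product C (K = 0.160, k = 3.30 /h, Ea = 107 kJ/mol, ΔH = −34.0 kJ/mol)
    (constants at 90 °C)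

Left unchanged, the flask reached 20.3%. With the keep, ash then reckons to 33.3%, and the ash flask gave 33.1%.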